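The retrosynthesis cuts the bridge bond CH2–C6 of ring A (enolised triketone), the bridge bond CH2–C3 of ring B (central butyrylphloroglucinol), the C4–CH2(geranyl) bond at the quaternary carbon of ring A and the three aryl–acyl bonds. In ring D (pyran O1–C2–C3–C4–C4a–C8a) it cuts O1–C2 and re-ties it as O1–C3, which gives a 2-isopropenyl-2,3-dihydrobenzofuran.
Forward: phloroglucinol gives phlorobutyrophenone, which is used twice. Its mono-MOM ether is annulated with isoprene dibromide to the five-membered O-ring, and this ring is then expanded to ring D. Rings C/D, B and A are joined in that order by two Mannich base/ortho-quinone methide additions.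
Enabling feature: O1 sits on C8a next to C8–C(=O)Pr, so it is an acidic ortho-acylphenol oxygen that can leave from and return to an allylpalladium unit reversibly. C4–C3–C2(CH3)2 is an isoprene unit, so ring D is a constitutional isomer of the isopropenyl five-ring and the thermodynamic sink of that manifold.
Stereochemistry: the only stereocentre, quaternary C4 of ring A, is set by a ligand-controlled palladium-catalysed asymmetric allylic dearomatisation of a chlorine-blocked methylphloracetophenone with geranyl methyl carbonate. The E-alkene comes from geraniol. The racemic centre of the five-ring precursor is erased in the key step.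

Key step: step 5

Assumption: one enantiomer of the ligand is taken to give the configuration drawn for 20, with the sense of induction to be established on the first run; enolised triketones are drawn in the tautomer of the target SMILES, and the CIP descriptors refer to that tautomer.

Step 1
Reactants: 1 phloroglucinol
Product: 2 phlorobutyrophenone, 1-(2,4,6-trihydroxyphenyl)butan-1-one
Conditions: PrCOCl (1.05 equiv), AlCl3 (3.5 equiv), CH2Cl2/PhNO2, 0 → 40 °C; ice/aq HCl
Reagents that add atoms: butyryl chloride, CCCC(=O)Cl
Why: Friedel–Crafts C-acylation of the very electron-rich triol should stop at the monoketone because the chelated aryl ketone–AlCl3 complex is deactivated.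

Step 2
Reactants: 2 phlorobutyrophenone
Product: 3 1-[2,6-dihydroxy-4-(methoxymethoxy)phenyl]butan-1-one
Conditions: MOMCl (1.05 equiv), iPr2NEt (1.1 equiv), CH2Cl2, 0 °C
Reagents that add atoms: chloromethyl methyl ether, COCCl
Why: Williamson-type O-alkylation under weak base should take the para hydroxyl, the most acidic one and the only one neither chelated to nor crowded by the butyryl group, so that later only the oxygen next to the ketone can enter the heterocycle.

Step 3
Reactants: 4 isoprene
Product: 5 (E)-1,4-dibromo-2-methylbut-2-ene
Conditions: Br2 (1.0 equiv), CH2Cl2, −20 °C → rt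
Reagents that add atoms: bromine, BrBr
Why: Electrophilic 1,4-addition of bromine to the diene under equilibrating conditions should give the E-configured 1,4-dibromide.

Step 4
Reactants: 3 1-[2,6-dihydroxy-4-(methoxymethoxy)phenyl]butan-1-one; 5 (E)-1,4-dibromo-2-methylbut-2-ene
Product: 6 rac-1-[6-hydroxy-4-(methoxymethoxy)-2-(prop-1-en-2-yl)-2,3-dihydro-1-benzofuran-7-yl]butan-1-one
Conditions: NaH (2.1 equiv), toluene/THF, 0 °C; then 5 (1.0 equiv), 70 °C
Reagents that add atoms: none
Why: In this Nickl benzofuran synthesis the sodium phenoxide in a weakly polar medium is C-alkylated ortho to O− by the prenyl-like CH2Br terminus, the neighbouring phenoxide (the only free flanking oxygen) then closes 5-exo by SN2' displacement of the second bromide, and the new C2 stereocentre is racemic and is erased in step 5.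

Step 5
Reactants: 6 rac-1-[6-hydroxy-4-(methoxymethoxy)-2-(prop-1-en-2-yl)-2,3-dihydro-1-benzofuran-7-yl]butan-1-one
Product: 9 1-[7-hydroxy-5-(methoxymethoxy)-2,2-dimethyl-2H-chromen-8-yl]butan-1-one, via dienylphenol 7 (not isolated), via vinyl ortho-quinone methide 8 (not isolated)
Conditions: Pd(PPh3)4 (5 mol %), toluene (0.02 M), 90 °C, Ar
Reagents that add atoms: none
Why: Proposed new method: Pd(PPh3)4 ionises the allylic C2–O1 bond of 6 (benzofuran numbering), whose leaving group is the ortho-butyrylphenoxide (a vinylogous carboxylate), and loss of a benzylic C3–H from the η3-allyl complex opens the five-membered ring to dienylphenol 7 and a palladium hydride. Re-addition of H–Pd to the terminal CH2 of 7 gives the 1,1-dimethyl-3-aryl-η3-allyl phenoxide, which is the zerovalent palladium complex of vinyl ortho-quinone methide 8; π-σ-π exchange sets the geometry needed for closure, and after release of 8 the ring closes, so that O1 has moved from ring carbon C2 to the former exocyclic carbon and the ring has grown by one atom. The closest known reaction types are the palladium-catalysed 1,4-elimination of allylic aryl ethers to 1,3-dienes (Tsuji–Trost manifold) and the Pd(PPh3)4-catalysed reversible addition of acidic O–H groups across 1,3-dienes, and their pairing inside one molecule as a ring expansion is what is new. Ring D closes by a disrotatory oxa-6π electrocyclisation of 8 (equivalently a 6-endo attack of O1 on the CMe2 terminus of the allyl unit), driven by rearomatisation of ring C. No stereocentre is formed, and the C2 stereocentre of racemic 6 is erased, so both enantiomers converge on achiral 9. The step needs O1 rather than the other flanking oxygen to close, which the MOM ether secures; it needs the six-membered ether to be the sink, which follows because any other allylic ether open to the ion pair re-ionises whereas 9 is conjugated, unstrained and hindered at its tertiary C–O bond; and it needs intramolecular events to outrun C-allylation at the free aromatic C–H, which high dilution secures.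

Step 6
Reactants: 9 1-[7-hydroxy-5-(methoxymethoxy)-2,2-dimethyl-2H-chromen-8-yl]butan-1-one
Product: 10 1-(5,7-dihydroxy-2,2-dimethyl-2H-chromen-8-yl)butan-1-one
Conditions: HCl (cat., 0.5 M in MeOH), 40 °C
Reagents that add atoms: none
Why: Acid-catalysed acetal exchange with methanol removes the MOM helper under conditions that acyl-substituted 2,2-dimethylchromenes of this class tolerate.

Step 7
Reactants: 10 1-(5,7-dihydroxy-2,2-dimethyl-2H-chromen-8-yl)butan-1-one
Product: 11 1-{6-[(dimethylamino)methyl]-5,7-dihydroxy-2,2-dimethyl-2H-chromen-8-yl}butan-1-one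
Conditions: Eschenmoser's salt (1.05 equiv), Et3N (1.1 equiv), CH2Cl2, 0 °C → rt
Reagents that add atoms: N,N-dimethylmethyleneiminium iodide (Eschenmoser's salt), C=[N+](C)C.[I-]
Why: The Mannich aminomethylation can only take C6, the single free ring position, which lies between two hydroxyls and is far more nucleophilic than the chromene alkene.

Step 8
Reactants: 11 1-{6-[(dimethylamino)methyl]-5,7-dihydroxy-2,2-dimethyl-2H-chromen-8-yl}butan-1-one; 2 phlorobutyrophenone
Product: 13 1-{3-[(8-butanoyl-5,7-dihydroxy-2,2-dimethyl-2H-chromen-6-yl)methyl]-2,4,6-trihydroxyphenyl}butan-1-one, via chromene ortho-quinone methide 12 (not isolated)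
Conditions: 2 (3 equiv), 1,4-dioxane, 80 °C, slow N2 stream
Reagents that add atoms: none
Why: Thermal retro-Mannich loss of dimethylamine gives ortho-quinone methide 12, which takes up one of the two equivalent free carbons of 2 in a Michael-type Friedel–Crafts addition, while the excess of 2 suppresses double alkylation and removal of the amine limits base-induced bridge scrambling.

Step 9
Reactants: 13 1-{3-[(8-butanoyl-5,7-dihydroxy-2,2-dimethyl-2H-chromen-6-yl)methyl]-2,4,6-trihydroxyphenyl}butan-1-one
Product: 14 1-{3-[(8-butanoyl-5,7-dihydroxy-2,2-dimethyl-2H-chromen-6-yl)methyl]-5-[(dimethylamino)methyl]-2,4,6-trihydroxyphenyl}butan-1-one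
Conditions: Eschenmoser's salt (1.0 equiv), Et3N (1.1 equiv), CH2Cl2, 0 °C → rt
Reagents that add atoms: N,N-dimethylmethyleneiminium iodide (Eschenmoser's salt), C=[N+](C)C.[I-]
Why: The Mannich reaction is site-specific because ring B carries the only aromatic C–H left in 13.

Step 10
Reactants: 15 2-methylphloroglucinol (2,4,6-trihydroxytoluene)
Product: 16 1-(2,4,6-trihydroxy-3-methylphenyl)ethan-1-one
Conditions: AcCl (1.1 equiv), AlCl3 (3.5 equiv), CH2Cl2/PhNO2, 0 → 40 °C; ice/aq HCl
Reagents that add atoms: acetyl chloride, CC(=O)Cl
Why: Friedel–Crafts acylation takes one of the two equivalent free ring carbons and should stop there through deactivation by the chelated ketone.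

Step 11
Reactants: 16 1-(2,4,6-trihydroxy-3-methylphenyl)ethan-1-one
Product: 17 1-(3-chloro-2,4,6-trihydroxy-5-methylphenyl)ethan-1-one
Conditions: SO2Cl2 (1.0 equiv), CHCl3, EtOH (trace), 0 °C → rt
Reagents that add atoms: sulfuryl chloride, O=S(=O)(Cl)Cl
Why: Electrophilic aromatic chlorination of the last free ring carbon, well known for acylphloroglucinols, installs a removable block that is inert to zerovalent palladium and directs the later alkylation to the methyl-bearing carbon.

Step 12
Reactants: 18 geraniol
Product: 19 geranyl methyl carbonate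
Conditions: ClCO2Me (1.2 equiv), pyridine (1.5 equiv), CH2Cl2, 0 °C
Reagents that add atoms: methyl chloroformate, COC(=O)Cl
Why: Acylation of the primary allylic alcohol leaves the E-alkene untouched and provides a leaving group that delivers its own base on ionisation.

Step 13
Reactants: 17 1-(3-chloro-2,4,6-trihydroxy-5-methylphenyl)ethan-1-one; 19 geranyl methyl carbonate
Product: 20 (S)-2-acetyl-6-chloro-4-[(2E)-3,7-dimethylocta-2,6-dienyl]-3,5-dihydroxy-4-methylcyclohexa-2,5-dien-1-one
Conditions: Pd2(dba)3·CHCl3 (2.5 mol %), trans-N,N'-bis[2-(diphenylphosphino)benzoyl]cyclohexane-1,2-diamine (7.5 mol %, enantiomer chosen for (S)-20), 19 (1.1 equiv), toluene, rt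
Reagents that add atoms: none
Why: Proposed new method: zerovalent palladium ionises 19 to the η3-geranyl complex and, after loss of CO2, methoxide, which deprotonates 17; O-allylation is reversible under the catalyst and the acetyl- and chlorine-bearing carbons are deactivated, so the phenoxide should attack the unsubstituted allyl terminus through its methyl-bearing carbon to give the linear, E-configured, dearomatised product; the two faces of the flat nucleophile differ because one flank of the reacting carbon is the free phenoxide next to chlorine and the other a hydroxyl locked in a hydrogen bond to the acetyl group, and the chiral pocket of the ligand reads this difference and sets the quaternary stereocentre; the closest known reaction types are the palladium-catalysed intermolecular asymmetric allylic dearomatisation of 1-alkyl-2-naphthols, the palladium-catalysed asymmetric linear geranylation of 3-substituted oxindoles and the racemic alkylative dearomatisation of acylphloroglucinols.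

Step 14
Reactants: 20 (S)-2-acetyl-6-chloro-4-[(2E)-3,7-dimethylocta-2,6-dienyl]-3,5-dihydroxy-4-methylcyclohexa-2,5-dien-1-one
Product: 21 (R)-2-acetyl-4-[(2E)-3,7-dimethylocta-2,6-dienyl]-3,5-dihydroxy-4-methylcyclohexa-2,5-dien-1-one
Conditions: Zn dust (3 equiv), AcOH/THF, rt
Reagents that add atoms: none
Why: Reductive dehalogenation of an alpha-chloro-beta-dicarbonyl through its zinc enolate removes the block without touching the alkenes or the quaternary carbon, whose descriptor changes only because the CIP priorities change.

Step 15
Reactants: 14 1-{3-[(8-butanoyl-5,7-dihydroxy-2,2-dimethyl-2H-chromen-6-yl)methyl]-5-[(dimethylamino)methyl]-2,4,6-trihydroxyphenyl}butan-1-one; 21 (R)-2-acetyl-4-[(2E)-3,7-dimethylocta-2,6-dienyl]-3,5-dihydroxy-4-methylcyclohexa-2,5-dien-1-one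
Product: 23 CNP0103039.1 (target), via dimer ortho-quinone methide 22 (not isolated)
Conditions: 21 (1.1 equiv), 1,4-dioxane, 60 °C, slow N2 stream; wash with aq citric acid
Reagents that add atoms: none
Why: The strongly acidic enol 21 protonates the Mannich base, so that dimethylamine leaves at moderate temperature, and ortho-quinone methide 22 is taken up in a Michael addition by C6 of the enolate, its only free carbon nucleophile, while the quaternary stereocentre is not involved.

Compound list
1 | phloroglucinol | Oc1cc(O)cc(O)c1 | starting material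
2 | phlorobutyrophenone, 1-(2,4,6-trihydroxyphenyl)butan-1-one | CCCC(=O)c1c(O)cc(O)cc1O | intermediate
3 | 1-[2,6-dihydroxy-4-(methoxymethoxy)phenyl]butan-1-one | CCCC(=O)c1c(O)cc(OCOC)cc1O | intermediate
4 | isoprene | CC(=C)C=C | starting material
5 | (E)-1,4-dibromo-2-methylbut-2-ene | BrC/C=C(\C)CBr | intermediate
6 | rac-1-[6-hydroxy-4-(methoxymethoxy)-2-(prop-1-en-2-yl)-2,3-dihydro-1-benzofuran-7-yl]butan-1-one | CCCC(=O)c1c(O)cc(OCOC)c2c1OC(C2)C(C)=C | intermediate
7 | dienylphenol, 1-{2,6-dihydroxy-4-(methoxymethoxy)-3-[(1E)-3-methylbuta-1,3-dienyl]phenyl}butan-1-one | CCCC(=O)c1c(O)cc(OCOC)c(/C=C/C(C)=C)c1O | intermediate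
8 | vinyl ortho-quinone methide, 2-butanoyl-3-hydroxy-5-(methoxymethoxy)-6-(3-methylbut-2-enylidene)cyclohexa-2,4-dien-1-one | CCCC(=O)C1=C(O)C=C(OCOC)C(=CC=C(C)C)C1=O | intermediate
9 | 1-[7-hydroxy-5-(methoxymethoxy)-2,2-dimethyl-2H-chromen-8-yl]butan-1-one | CCCC(=O)c1c(O)cc(OCOC)c2C=CC(C)(C)Oc12 | intermediate
10 | 1-(5,7-dihydroxy-2,2-dimethyl-2H-chromen-8-yl)butan-1-one | CCCC(=O)c1c(O)cc(O)c2C=CC(C)(C)Oc12 | intermediate
11 | 1-{6-[(dimethylamino)methyl]-5,7-dihydroxy-2,2-dimethyl-2H-chromen-8-yl}butan-1-one | CCCC(=O)c1c(O)c(CN(C)C)c(O)c2C=CC(C)(C)Oc12 | intermediate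
12 | chromene ortho-quinone methide, 8-butanoyl-7-hydroxy-2,2-dimethyl-6-methylidene-2H-chromen-5(6H)-one | CCCC(=O)C1=C(O)C(=C)C(=O)C2=C1OC(C)(C)C=C2 | intermediate
13 | 1-{3-[(8-butanoyl-5,7-dihydroxy-2,2-dimethyl-2H-chromen-6-yl)methyl]-2,4,6-trihydroxyphenyl}butan-1-one | CCCC(=O)c1c(O)cc(O)c(Cc2c(O)c3c(c(C(=O)CCC)c2O)OC(C)(C)C=C3)c1O | intermediate
14 | 1-{3-[(8-butanoyl-5,7-dihydroxy-2,2-dimethyl-2H-chromen-6-yl)methyl]-5-[(dimethylamino)methyl]-2,4,6-trihydroxyphenyl}butan-1-one | CCCC(=O)c1c(O)c(CN(C)C)c(O)c(Cc2c(O)c3c(c(C(=O)CCC)c2O)OC(C)(C)C=C3)c1O | intermediate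
15 | 2-methylphloroglucinol (2,4,6-trihydroxytoluene) | Cc1c(O)cc(O)cc1O | starting material
16 | 1-(2,4,6-trihydroxy-3-methylphenyl)ethan-1-one | CC(=O)c1c(O)cc(O)c(C)c1O | intermediate
17 | 1-(3-chloro-2,4,6-trihydroxy-5-methylphenyl)ethan-1-one | CC(=O)c1c(O)c(Cl)c(O)c(C)c1O | intermediate
18 | geraniol | CC(C)=CCC/C(C)=C/CO | starting material
19 | geranyl methyl carbonate | COC(=O)OC/C=C(\C)CCC=C(C)C | intermediate
20 | (S)-2-acetyl-6-chloro-4-[(2E)-3,7-dimethylocta-2,6-dienyl]-3,5-dihydroxy-4-methylcyclohexa-2,5-dien-1-one | ClC1=C(O)[C@@](C)(C/C=C(\C)CCC=C(C)C)C(O)=C(C(C)=O)C1=O | intermediate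
21 | (R)-2-acetyl-4-[(2E)-3,7-dimethylocta-2,6-dienyl]-3,5-dihydroxy-4-methylcyclohexa-2,5-dien-1-one | C1=C(O)[C@@](C)(C/C=C(\C)CCC=C(C)C)C(O)=C(C(C)=O)C1=O | intermediate
22 | dimer ortho-quinone methide, ring B of 14 as 2-butanoyl-3,5-dihydroxy-type methylidene-cyclohexadienone after loss of dimethylamine | CCCC(=O)C1=C(O)C(=C)C(=O)C(Cc2c(O)c3c(c(C(=O)CCC)c2O)OC(C)(C)C=C3)=C1O | intermediate
23 | CNP0103039.1, (R)-2-acetyl-6-({3-butanoyl-5-[(8-butanoyl-5,7-dihydroxy-2,2-dimethyl-2H-chromen-6-yl)methyl]-2,4,6-trihydroxyphenyl}methyl)-4-[(2E)-3,7-dimethylocta-2,6-dienyl]-3,5-dihydroxy-4-methylcyclohexa-2,5-dien-1-one | CCCC(=O)c1c(O)c(CC2=C(O)[C@@](C)(C/C=C(\C)CCC=C(C)C)C(O)=C(C(C)=O)C2=O)c(O)c(Cc2c(O)c3c(c(C(=O)CCC)c2O)OC(C)(C)C=C3)c1O | target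

Total step count: 15. Longest linear sequence: 9 steps (1, 2, 4, 5, 6, 7, 8, 9, 15).

Steps most likely to fail

Step 5 (labelled). The catalyst may stall after ring opening, the hydride may not return to the diene terminus, or intermolecular C-allylation of the free aromatic position may drain the allyl complex. The fallback gives up the five-membered precursor and sets out from 3. Condensation of 3 with 3-methylbut-2-enal under catalysis by ethylenediammonium diacetate in refluxing toluene is a known Knoevenagel-type condensation at the free carbon next to the free hydroxyl, followed by oxa-6π electrocyclisation. It passes through the same vinyl ortho-quinone methide 8 and comes back to the route at 9, with the MOM ether again fixing the regiochemistry. Steps 3 and 4 then fall away, and no compound outside the list arises (F0).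

Step 13 (labelled). Facial discrimination of the nearly symmetric phenoxide may be poor, some alkylation may occur at the chlorinated carbon, and π-σ-π exchange may erode the E-geometry. The fallback uses known chemistry, sets out from 17 and comes back at 21.
- Alkylative dearomatisation of 17 with geranyl bromide and aqueous KOH at 0 °C gives the racemic chloro dienone F1.
- Zn/AcOH then gives the racemic enol F2.
- This strong enolic acid is resolved classically by fractional crystallisation of its 1-phenylethylammonium salt F3. The amine is taken as the enantiomer whose salt with 21 proves less soluble.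
- Dilute aqueous HCl liberates 21.

Step 4. O-alkylation may win over C-alkylation, the phenoxide may attack the other bromide terminus, or a second annulation may follow. The fallback separates the two bond formations, sets out from 3 and comes back at 6.
- C-prenylation of 3 with prenyl bromide in aqueous KOH, a standard reaction of acylphloroglucinols, gives the prenylphenol F4.
- A Wacker-type oxidative cyclisation follows with Pd(OAc)2 (cat.), Cu(OAc)2 (cat.) and O2 in MeOH/H2O. This is a 5-exo oxypalladation by divalent palladium followed by β-hydride loss from a methyl group, and it gives 6.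

Further compounds
F0 | step 5 | none | none
F1 | step 13 | rac-2-acetyl-6-chloro-4-[(2E)-3,7-dimethylocta-2,6-dienyl]-3,5-dihydroxy-4-methylcyclohexa-2,5-dien-1-one | ClC1=C(O)C(C)(C/C=C(\C)CCC=C(C)C)C(O)=C(C(C)=O)C1=O
F2 | step 13 | rac-2-acetyl-4-[(2E)-3,7-dimethylocta-2,6-dienyl]-3,5-dihydroxy-4-methylcyclohexa-2,5-dien-1-one | C1=C(O)C(C)(C/C=C(\C)CCC=C(C)C)C(O)=C(C(C)=O)C1=O
F3 | step 13 | 1-phenylethylammonium salt of 21 (hand of the amine not drawn) | C1=C([O-])[C@@](C)(C/C=C(\C)CCC=C(C)C)C(O)=C(C(C)=O)C1=O.CC([NH3+])c1ccccc1
F4 | step 4 | 1-[2,6-dihydroxy-4-(methoxymethoxy)-3-(3-methylbut-2-enyl)phenyl]butan-1-one | CCCC(=O)c1c(O)cc(OCOC)c(CC=C(C)C)c1O
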